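The route cuts the nine-membered ring C2–C3–C4–C5–C10–C12–C13–C14–C15 at C4–C5. In this ring the ketone-equivalent C2 (later the exocyclic methylene carbon) and the ether-bearing C10 are 1,5-related, the signature of an oxy-Cope product. One anionic [3,3] shift of a 1,2-dialkenylcyclopentanol therefore expands the five-membered ring to the cyclononenone, forms C4–C5, sets C5 and leaves the C10=C12 alkene for chroman closure, with the cyclobutane (C14–C17) carried intact. The precursor is an enantiopure 6,6-dimethylbicyclo[3.2.0]heptan-2-ol with an exo vinyl group on C2 and, on C12, an endo (E)-butenyl chain ending in a MOM-protected phloroglucinol ring.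

Key step: step 9

Remark: atom labels C1–C32 are those of the target SMILES read from left to right; racemate 3 is written as its two enantiomers joined by a dot, and the configuration of adduct 6 would be assigned by X-ray analysis before the (1R,5R) series is carried on.

Step 1
Reactants: 1 cyclopent-2-en-1-one; 2 2-methylpropene
Product: 3 rac-(1R*,5R*)-6,6-dimethylbicyclo[3.2.0]heptan-2-one
Conditions: hν (Hg lamp, Pyrex), excess 2, CH2Cl2, −78 °C; distillation
Reagents that add atoms: none
Why: Triplet enone–alkene [2+2] photocycloaddition; the electron-rich alkene adds head-to-tail so that the CMe2 carbon (C17) bonds to the enone β-carbon (C14), and the five-membered ring enforces the cis fusion at C14/C15, formed as a racemate.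

Step 2
Reactants: 3 rac-6,6-dimethylbicyclo[3.2.0]heptan-2-one; 4 (S)-N,S-dimethyl-S-phenylsulfoximine
Product: 6 (1R,2S,5R)-6,6-dimethyl-2-{[(S)-N-methyl-S-phenylsulfonimidoyl]methyl}bicyclo[3.2.0]heptan-2-ol, via lithiated sulfoximine 5 (not isolated)
Conditions: 4, n-BuLi, THF, −78 °C; then 3; aq NH4Cl; chromatographic separation of the two diastereomers
Reagents that add atoms: none
Why: Carbonyl addition of the enantiopure sulfoximine carbanion from the convex face turns the two enantiomers of 3 into diastereomeric β-hydroxysulfoximines that should separate on silica (resolution through covalent diastereomers); the carbinol centre formed by exo attack is temporary.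

Step 3
Reactants: 6 β-hydroxysulfoximine adduct
Product: 7 (1R,5R)-6,6-dimethylbicyclo[3.2.0]heptan-2-one
Conditions: toluene, 110 °C
Reagents that add atoms: none
Why: β-Hydroxysulfoximines undergo thermal retro-addition, which should release the ketone with C14 and C15 untouched and return the auxiliary.

Step 4
Reactants: 8 phloroglucinol
Product: 9 1,3,5-tris(methoxymethoxy)benzene
Conditions: MOMCl, i-Pr2NEt, CH2Cl2/DMF, 0 °C → rt
Reagents that add atoms: chloromethyl methyl ether, COCCl
Why: Threefold O-alkylation of the phenols with the hard electrophile MOMCl under amine base (acetal formation); the MOM groups later direct lithiation and are removed by the acid that closes the chroman.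

Step 5
Reactants: 9 1,3,5-tris(methoxymethoxy)benzene; 10 1-bromobut-2-yne
Product: 12 2-(but-2-yn-1-yl)-1,3,5-tris(methoxymethoxy)benzene, via aryllithium 11 (not isolated)
Conditions: n-BuLi, THF, 0 °C; then 10, −78 °C → rt
Reagents that add atoms: none
Why: Directed ortho-metalation between two MOM ethers (all three ring positions are equivalent) followed by SN2 alkylation of the aryllithium with the primary propargylic bromide.

Step 6
Reactants: 12 2-(but-2-yn-1-yl)-1,3,5-tris(methoxymethoxy)benzene
Product: 14 2-[(2E)-3-iodobut-2-en-1-yl]-1,3,5-tris(methoxymethoxy)benzene, via alkenylzirconocene chloride 13 (not isolated)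
Conditions: Cp2Zr(H)Cl, THF, rt → 40 °C; then iodine, 0 °C
Reagents that add atoms: iodine, [I][I]
Why: Syn hydrozirconation of the internal alkyne puts zirconium on the less hindered methyl-bearing carbon and iodinolysis proceeds with retention, so iodine ends trans to the benzylic CH2 (E); iodine without an activator should leave the electron-rich arene alone.

Step 7
Reactants: 7 (1R,5R)-6,6-dimethylbicyclo[3.2.0]heptan-2-one; 14 (E)-alkenyl iodide
Product: 17 (1R,3R,5R)-6,6-dimethyl-3-{(2E)-4-[2,4,6-tris(methoxymethoxy)phenyl]but-2-en-2-yl}bicyclo[3.2.0]heptan-2-one, via lithium enolate 15 (not isolated), via lithium dienolate 16 (not isolated)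
Conditions: LiN(SiMe3)2 (2.4 equiv), Pd2(dba)3, P(t-Bu)3, THF, rt; then AcOH, −78 °C
Reagents that add atoms: none
Why: Palladium-catalysed α-alkenylation of a ketone enolate (zerovalent palladium inserts into the C–I bond, the enolate of the only α-CH2 transmetalates, reductive elimination forms C12–C10 with retention of the E geometry); excess base holds the product as dienolate 16, and kinetic α-protonation from the convex face should give the β,γ-unsaturated ketone with the butenyl group endo at C12.

Step 8
Reactants: 17 α-alkenyl ketone; 18 vinylmagnesium bromide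
Product: 19 (1R,2R,3R,5R)-2-ethenyl-6,6-dimethyl-3-{(2E)-4-[2,4,6-tris(methoxymethoxy)phenyl]but-2-en-2-yl}bicyclo[3.2.0]heptan-2-ol
Conditions: 18, CeCl3, THF, −78 °C; aq NH4Cl
Reagents that add atoms: none
Why: 1,2-Addition of the vinyl organocerium reagent (CeCl3 curbs enolisation of the acidic β,γ-unsaturated ketone) from the convex face, which is also anti to the endo C12 substituent, so C2 is set with the vinyl group exo and trans to the butenyl chain.

Step 9
Reactants: 19 2-exo-vinyl-3-endo-alkenyl bicyclo[3.2.0]heptan-2-ol
Product: 22 (1R,5S,6E,9R)-6,10,10-trimethyl-5-[2,4,6-tris(methoxymethoxy)benzyl]bicyclo[7.2.0]undec-6-en-2-one, via potassium alkoxide 20 (not isolated), via potassium enolate 21 (not isolated)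
Conditions: KH, 18-crown-6, THF, 0 °C → rt; aq NH4Cl, −78 °C
Reagents that add atoms: none
Why: Deprotonation gives the crown-separated potassium alkoxide 20, in which the 1,5-diene C4=C3–C2–C12–C10=C5 undergoes a [3,3]-sigmatropic shift at or below room temperature: C4–C5 forms as C2–C12 breaks, and the enolate 21 (C2=C3) is protonated on quench without touching C15. The closest known reaction type is the anionic oxy-Cope ring expansion of 1,2-dialkenylcycloalkanols, here from five to nine members. The nine-membered ring is not closed end to end but arises by ring expansion: C3, C4, C5 and C10 are inserted into the C2–C12 bond of the cyclopentane while the cyclobutane stays fused at C14–C15. The new stereocenter C5 is set by suprafacial chirality transfer from C12 across the allyl unit C12–C10–C5 in a chair transition state in which both ring bonds (C2–C15, C12–C13) and the benzylic carbon C6 of the E side chain are equatorial, which should give 5S together with the E C10=C12 alkene. The step needs the chair [3,3] path to win over fragmentation or a 1,3-shift; the trans arrangement of the two alkenyl groups cannot reach a boat, and the low temperature allowed by the dissociated alkoxide should disfavour the stepwise paths.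

Step 10
Reactants: 22 cis-fused cyclononenone
Product: 23 (1S,5S,6E,9R)-6,10,10-trimethyl-5-[2,4,6-tris(methoxymethoxy)benzyl]bicyclo[7.2.0]undec-6-en-2-one
Conditions: t-BuOK (cat.), t-BuOH/THF, rt
Reagents that add atoms: none
Why: Base-mediated epimerisation through the C2=C15 enolate should move the ring fusion to the thermodynamically preferred trans arrangement (C15 becomes S), as expected for a cyclobutane fused to a nine-membered ring; C5 is not enolisable and stays.

Step 11
Reactants: 23 trans-fused cyclononenone
Product: 25 (5S,10R,14R,15S)-chroman-5,7-diol ketone, via free triol 24 (not isolated)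
Conditions: HCl, MeOH, 45 °C
Reagents that add atoms: none
Why: Acid cleaves the MOM acetals and then protonates the trisubstituted alkene at C12 (Markovnikov), and an ortho phenol (the two are equivalent) traps the tertiary C10 cation in a six-membered closure, the acid-catalysed phenol–alkene cyclisation to a chroman; C10 is set under control of C5 through a chair-like closure with both nine-membered-ring bonds (C5–C4, C10–C12) equatorial, which corresponds to the trans-fused 10R isomer.

Step 12
Reactants: 25 chroman-5,7-diol ketone; 26 2-methylpropanoyl chloride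
Product: 27 C25-(2-methylpropanoyl) chroman-5,7-diol ketone
Conditions: 26, TiCl4, CH2Cl2, 0 °C → rt
Reagents that add atoms: none
Why: Friedel–Crafts C-acylation of a phloroglucinol monoether, in which TiCl4 bound to both phenoxides should steer the acylium to C25 (flanked by the two hydroxyls) in preference to C20 next to the ring oxygen; no stereocenter is formed.

Step 13
Reactants: 27 acylated chroman-diol ketone
Product: 28 C2-methylene acylated chroman-5,7-diol
Conditions: Ph3PCH3Br, t-BuOK (excess), toluene/THF, 60 °C
Reagents that add atoms: methyltriphenylphosphonium bromide, C[P+](c1ccccc1)(c1ccccc1)c1ccccc1.[Br-]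
Why: Wittig methylenation of the hindered C2 ketone with excess ylide; the phenols consume two equivalents and, as phenoxides, switch off the aryl ketone, and the trans ring fusion is the stable one so C15 is not at risk.

Step 14
Reactants: 28 C2-methylene acylated chroman-5,7-diol
Product: 30 target CNP0497637.2, via C20-monomethyl phenol 29 (not isolated)
Conditions: NaOMe, MeI, MeOH, 0 °C → rt; aq HCl work-up
Reagents that add atoms: iodomethane, CI
Why: Dearomative double C-methylation of an acylphloroglucinol (phenoxide C-alkylation in methanol): the only free ring carbon C20 is methylated and then methylated again to the gem-dimethyl cyclohexadienone, which is the enolised β-triketone of the target; no stereocenter is formed.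

Compound list
1 | cyclopent-2-en-1-one | O=C1C=CCC1 | starting material
2 | 2-methylpropene | C=C(C)C | starting material
3 | rac-(1R*,5R*)-6,6-dimethylbicyclo[3.2.0]heptan-2-one (cis-fused, both enantiomers) | O=C1CC[C@@H]2[C@H]1CC2(C)C.O=C1CC[C@H]2[C@@H]1CC2(C)C | intermediate
4 | (S)-N,S-dimethyl-S-phenylsulfoximine | CN=[S@@](C)(=O)c1ccccc1 | starting material
5 | (S)-S-(lithiomethyl)-N-methyl-S-phenylsulfoximine | CN=[S@@](C[Li])(=O)c1ccccc1 | intermediate
6 | (1R,2S,5R)-6,6-dimethyl-2-{[(S)-N-methyl-S-phenylsulfonimidoyl]methyl}bicyclo[3.2.0]heptan-2-ol (exo CH2S, endo OH) | CN=[S@@](C[C@]1(O)CC[C@@H]2[C@H]1CC2(C)C)(=O)c1ccccc1 | intermediate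
7 | (1R,5R)-6,6-dimethylbicyclo[3.2.0]heptan-2-one | O=C1CC[C@@H]2[C@H]1CC2(C)C | intermediate
8 | phloroglucinol (benzene-1,3,5-triol) | Oc1cc(O)cc(O)c1 | starting material
9 | 1,3,5-tris(methoxymethoxy)benzene | COCOc1cc(OCOC)cc(OCOC)c1 | intermediate
10 | 1-bromobut-2-yne | CC#CCBr | starting material
11 | 2,4,6-tris(methoxymethoxy)phenyllithium | [Li]c1c(OCOC)cc(OCOC)cc1OCOC | intermediate
12 | 2-(but-2-yn-1-yl)-1,3,5-tris(methoxymethoxy)benzene | CC#CCc1c(OCOC)cc(OCOC)cc1OCOC | intermediate
13 | chlorobis(cyclopentadienyl){(2E)-4-[2,4,6-tris(methoxymethoxy)phenyl]but-2-en-2-yl}zirconium | C/C(=C\Cc1c(OCOC)cc(OCOC)cc1OCOC)[Zr](Cl)(C1C=CC=C1)C1C=CC=C1 | intermediate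
14 | 2-[(2E)-3-iodobut-2-en-1-yl]-1,3,5-tris(methoxymethoxy)benzene | I/C(C)=C/Cc1c(OCOC)cc(OCOC)cc1OCOC | intermediate
15 | lithium enolate of 7 (C2=C12) | [Li]OC1=CC[C@@H]2[C@H]1CC2(C)C | intermediate
16 | lithium dienolate of 17 (C2=C12 conjugated to C10=C5) | [Li]OC1=C(/C(C)=C/Cc2c(OCOC)cc(OCOC)cc2OCOC)C[C@@H]2[C@H]1CC2(C)C | intermediate
17 | (1R,3R,5R)-6,6-dimethyl-3-{(2E)-4-[2,4,6-tris(methoxymethoxy)phenyl]but-2-en-2-yl}bicyclo[3.2.0]heptan-2-one (butenyl endo) | O=C1[C@@H](/C(C)=C/Cc2c(OCOC)cc(OCOC)cc2OCOC)C[C@@H]2[C@H]1CC2(C)C | intermediate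
18 | vinylmagnesium bromide | C=C[Mg]Br | starting material
19 | (1R,2R,3R,5R)-2-ethenyl-6,6-dimethyl-3-{(2E)-4-[2,4,6-tris(methoxymethoxy)phenyl]but-2-en-2-yl}bicyclo[3.2.0]heptan-2-ol (vinyl exo, OH endo, butenyl endo) | C=C[C@]1(O)[C@@H](/C(C)=C/Cc2c(OCOC)cc(OCOC)cc2OCOC)C[C@@H]2[C@H]1CC2(C)C | intermediate
20 | potassium alkoxide of 19 | C=C[C@]1(O[K])[C@@H](/C(C)=C/Cc2c(OCOC)cc(OCOC)cc2OCOC)C[C@@H]2[C@H]1CC2(C)C | intermediate
21 | potassium enolate of 22 (C2=C3) | [K]OC1=CC[C@@H](Cc2c(OCOC)cc(OCOC)cc2OCOC)/C(C)=C/C[C@@H]2[C@H]1CC2(C)C | intermediate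
22 | (1R,5S,6E,9R)-6,10,10-trimethyl-5-[2,4,6-tris(methoxymethoxy)benzyl]bicyclo[7.2.0]undec-6-en-2-one (cis-fused cyclobutane) | O=C1CC[C@@H](Cc2c(OCOC)cc(OCOC)cc2OCOC)/C(C)=C/C[C@@H]2[C@H]1CC2(C)C | intermediate
23 | (1S,5S,6E,9R)-6,10,10-trimethyl-5-[2,4,6-tris(methoxymethoxy)benzyl]bicyclo[7.2.0]undec-6-en-2-one (trans-fused cyclobutane) | O=C1CC[C@@H](Cc2c(OCOC)cc(OCOC)cc2OCOC)/C(C)=C/C[C@@H]2[C@@H]1CC2(C)C | intermediate
24 | (1S,5S,6E,9R)-6,10,10-trimethyl-5-(2,4,6-trihydroxybenzyl)bicyclo[7.2.0]undec-6-en-2-one | O=C1CC[C@@H](Cc2c(O)cc(O)cc2O)/C(C)=C/C[C@@H]2[C@@H]1CC2(C)C | intermediate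
25 | (5S,10R,14R,15S)-chroman-5,7-diol ketone: target ring system with C2 ketone, phenols on C31 and C23, hydrogens on C20 and C25 | O=C1CC[C@H]2Cc3c(O)cc(O)cc3O[C@]2(C)CC[C@@H]2[C@@H]1CC2(C)C | intermediate
26 | 2-methylpropanoyl chloride (isobutyryl chloride) | CC(C)C(=O)Cl | starting material
27 | 25 carrying the 2-methylpropanoyl group on C25 | O=C1CC[C@H]2Cc3c(O)c(C(=O)C(C)C)c(O)cc3O[C@]2(C)CC[C@@H]2[C@@H]1CC2(C)C | intermediate
28 | 27 with the C2 ketone replaced by the exocyclic methylene C2=C1 | C=C1CC[C@H]2Cc3c(O)c(C(=O)C(C)C)c(O)cc3O[C@]2(C)CC[C@@H]2[C@@H]1CC2(C)C | intermediate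
29 | 28 carrying one methyl group on C20 (still aromatic) | C=C1CC[C@H]2Cc3c(O)c(C(=O)C(C)C)c(O)c(C)c3O[C@]2(C)CC[C@@H]2[C@@H]1CC2(C)C | intermediate
30 | CNP0497637.2 (5S,10R,14R,15S) | C=C1CC[C@H]2CC3=C(O[C@]2(C)CC[C@@H]2[C@@H]1CC2(C)C)C(C)(C)C(=O)C(C(=O)C(C)C)=C3O | target

Total step count: 14. Longest linear sequence: 11 steps (steps 1, 2, 3, 7–14; the arene branch, steps 4, 5, 6, 7–14, is equally long).

Steps most likely to fail

Step 9. The alkoxide may break the C2–C12 bond heterolytically and recombine in a 1,3-sense, or the trans-dialkenyl chair may be too strained to deliver the E-cyclononene, so that the rearrangement stalls or fragments. The fallback sets out from 17 and returns at 25. Ketone 17 would be epimerised at C12 with DBU to the exo-butenyl ketone F1. Vinylcerium addition from the convex face would then give the cis-1,2-dialkenyl alcohol F2, with both alkenyl groups exo. Under the same KH/18-crown-6 conditions F2 can use the boat transition state open to cis-dialkenyl systems and should give the less strained Z-cyclononenone F3. C5 keeps the 5S configuration because inverting C12 and the ring-alkene geometry together leaves the sense of chirality transfer unchanged. Base epimerisation at C15 would give the trans-fused Z-ketone F4. Acid treatment of F4 removes the MOM groups and closes the chroman through the same C10 cation as in step 11, which rejoins the route at 25.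

Step 11. The phenol may capture the C10 cation from the wrong face (giving the cis-fused C10 epimer), a 1,2-hydride shift from C5 may precede capture, or the C2 carbonyl oxygen may intercept the cation across the ring. The fallback sets out from 22 and returns at 25. The ring closure would be moved ahead of the C15 epimerisation, so that it runs on a nine-membered ring of different shape. HCl in methanol on 22 would give the chroman-diol ketone with the cyclobutane still cis-fused F5. Treatment of F5 with t-BuOK in t-BuOH then equilibrates C15 and gives 25.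

Step 12. The acylium may attack C20, the more exposed carbon next to the ring oxygen, instead of C25, or O-acylation may not be followed by migration to carbon. The fallback sets out from 25 and returns at 27. One equivalent of NBS in CH2Cl2 at −78 °C would block the more exposed position as the C20 bromide F6. TiCl4-mediated acylation with 26 can then only occur at C25 and gives the bromo ketone F7. Hydrogenolysis of the aryl bromide (H2, Pd/C, Et3N, EtOAc; no alkene is present at this stage) would give 27.

Further compounds
F1 | step 9 | (1R,3S,5R)-6,6-dimethyl-3-{(2E)-4-[2,4,6-tris(methoxymethoxy)phenyl]but-2-en-2-yl}bicyclo[3.2.0]heptan-2-one (butenyl exo) | O=C1[C@H](/C(C)=C/Cc2c(OCOC)cc(OCOC)cc2OCOC)C[C@@H]2[C@H]1CC2(C)C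
F2 | step 9 | C12 epimer of 19 (vinyl exo, butenyl exo, OH endo) | C=C[C@]1(O)[C@H](/C(C)=C/Cc2c(OCOC)cc(OCOC)cc2OCOC)C[C@@H]2[C@H]1CC2(C)C
F3 | step 9 | (6Z) isomer of 22 (cis-fused cyclobutane, 5S) | O=C1CC[C@@H](Cc2c(OCOC)cc(OCOC)cc2OCOC)/C(C)=C\C[C@@H]2[C@H]1CC2(C)C
F4 | step 9 | (6Z) isomer of 23 (trans-fused cyclobutane, 5S) | O=C1CC[C@@H](Cc2c(OCOC)cc(OCOC)cc2OCOC)/C(C)=C\C[C@@H]2[C@@H]1CC2(C)C
F5 | step 11 | C15 epimer of 25 (cis-fused cyclobutane) | O=C1CC[C@H]2Cc3c(O)cc(O)cc3O[C@]2(C)CC[C@@H]2[C@H]1CC2(C)C
F6 | step 12 | 25 carrying bromine on C20 | O=C1CC[C@H]2Cc3c(O)cc(O)c(Br)c3O[C@]2(C)CC[C@@H]2[C@@H]1CC2(C)C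
F7 | step 12 | 27 carrying bromine on C20 | O=C1CC[C@H]2Cc3c(O)c(C(=O)C(C)C)c(O)c(Br)c3O[C@]2(C)CC[C@@H]2[C@@H]1CC2(C)C
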